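The ratio of second to first end groups charged is 1.02, so first end groups are the limiting reagent by a small margin, and I treat the two fractions left as equal. I work with the fraction left, not the fraction made.

| flask | first end groups | second end groups | remark | time |
|---|---|---|---|---|
| alder | 0.10 M | 0.102 M | run made earlier |  |
| cedar | 0.067 M | 0.102 M | run made earlier |  |
| birch | 0.15 M | 0.102 M | run made earlier |  |
| south-east | 0.10 M | 0.102 M (fed, over 80 s) | all else is in the flask from the start; the feed brings no volume worth counting | 3.0 min |
| north-east | 0.10 M (fed, over 80 s) | 0.102 M | all else is in the flask from the start; the feed brings no volume worth counting | 3.0 min |
| south-west | 0.10 M (in portions, 3, over 80 s) | 0.102 M | first portion at the start, last at 80 s | 3.0 min |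
| south | 0.10 M | 0.102 M | everything together at the start | 3.0 min |

- the flask that comes out highest in amount of links, in percent of the first end groups charged, or "all alike" when all lie within 1.5 percentage points (south-east / north-east / south-west / south / all alike)
- links at the end, in percent of the first end groups charged, south-east
- links at the end, in percent of the first end groups charged, north-east
- links at the end, in percent of the first end groups charged, south-west
- links at the end, in percent of the first end groups charged, south

alder run (percent of the first end groups charged)

| time / s | links / % | first end groups / % |
|---|---|---|
| 10.0 | 13 | 84 |
| 25.0 | 30 | 70 |
| 50.0 | 45 | 50 |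
| 80.0 | 63 | 40 |
| 120 | 66 | 32 |

cedar run (percent of the first end groups charged)

| time / min | links / % | first end groups / % |
|---|---|---|
| 0.250 | 20 | 80 |
| 0.500 | 36 | 66 |
| 1.00 | 58 | 48 |
| 2.00 | 76 | 25 |
| 4.00 | 91 | 13 |

birch run (percent of the first end groups charged)

| time / min | links / % | first end groups / % |
|---|---|---|
| 0.250 | 20 | 82 |
| 0.500 | 33 | 68 |
| 1.00 | 46 | 57 |
| 2.00 | 55 | 42 |
| 4.00 | 64 | 37 |

(scatter of a reading: 2 percentage points)

I start with the main step, as in south, where everything goes in at the start. With equal fractions the rate goes as the square of the fraction left, so one over that fraction climbs in a straight line from one. Alder has the charges of south. Its last reading, a fraction left of 32.0% at 120 s, gives 1.06 min⁻¹. That is my clock, the rise per minute of one over the fraction left, and it carries the scatter of 2 percentage points in that reading. Over 3.0 min south keeps a fraction of 0.239, so links reach 76.1%.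

Next comes the addition. While a charge goes in, I let the clock tick at the share already charged. In south-east and north-east that share climbs steadily, so it averages half over the 80 s. In south-west it stands at 0.333 and then 0.667 for equal intervals, which averages the same half. So I take 40.0 s off the clock in these flasks. That leaves 140 s of full running, a fraction left of 0.287 and links of 71.3%. The rule is rough, and it gives south-east, north-east and south-west one number.

Last come the crystals. That step joins by-product and crystals, and neither stands in the rate of the main step as I take it, so I add nothing for it. By this reckoning south leads south-east, north-east and south-west by 4.8 points.

The forecast names south, with 75.5% there, 70.3% in south-east and north-east and 69.7% in south-west, a little under my numbers: “Batch comes out highest, since everything reacts at full concentration from the start.”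

The flasks give links of 76.3% in south, 70.7% in south-east and north-east, and 70.1% in south-west.

first end groups + second end groups → links + by-product (k = 0.170 M⁻¹ s⁻¹); crystals ⇌ by-product, rate k2*(cs2 - [by-product]) while solid is left; crystals form when [by-product] > cs2 (solubility = 39.0 mM, k = 0.430 s⁻¹) South-west stands 0.6 points below south-east, a gap my rule does not show. The neighbour is the south-west flask read earlier, at 2.0 min. The same rule takes 40.0 s off and leaves 80.0 s of full running, which gives a fraction left of 0.414 and links of 58.6%. That flask holds first end groups at 44.1% and links at 55.9% after 2.00 min.

The data stem from a simulated flask for an exercise; the scatter is artificial.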